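The ratio of target to isomer of the product tells me who leads and what share target holds, so I follow that ratio through the two earlier runs to forecast a new flask with [starting material] = 0.021 M.

| flask | starting material | remark | time |
|---|---|---|---|
| alpha | 0.029 M | run made earlier |  |
| epsilon | 0.046 M | run made earlier |  |
| flask | 0.021 M |  | 12 h |

| run | time / h | target / % | isomer of the product / % |
|---|---|---|---|
| alpha | 0.833 | 35.3 | 3.6 |
| alpha | 2.50 | 61.0 | 12.5 |
| alpha | 4.00 | 60.7 | 15.7 |
| alpha | 6.00 | 54.7 | 22.7 |
| alpha | 10.0 | 50.6 | 30.5 |
| alpha | 12.0 | 48.2 | 31.6 |
| epsilon | 0.833 | 34.4 | 4.2 |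
| epsilon | 2.50 | 59.8 | 10.8 |
| epsilon | 4.00 | 57.8 | 17.3 |
| epsilon | 6.00 | 53.9 | 21.8 |
| epsilon | 10.0 | 50.4 | 30.7 |
| epsilon | 12.0 | 49.2 | 31.8 |

(each reading ± 1 percentage point)

- share of target in target plus isomer of the product at 12 min
- share of target in target plus isomer of the product at 1.5 h
- share of target in target plus isomer of the product at 12 h
- which of target and isomer of the product there is more of at 12 h

- what was read earlier has a scatter of 1 percentage point, one standard deviation

Pooling both runs at each time, the ratio reads 8.94 at 0.833 h and falls steeply to 5.18 at 2.50 h, where target in the alpha run reads its peak of 61.0%. The knee comes next: 2.44 at 6.00 h, then 1.65 at 10.0 h. The last pooled reading, at 12.0 h, is 1.54, the end ratio, and it has not crossed: target still reads more than isomer of the product.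

I freeze this ratio against charge. Between the alpha and epsilon runs the charge rises 1.59-fold, yet the end ratio reads 1.53 and 1.55. The new charge lies below both, so this is an extrapolation. The end ratio gives a target share, the selectivity, of 60.6% at 12 h, with target ahead.

The forecast gives 93.5% at 12 min, 88% at 1.5 h, 60.5% at 12 h and target ahead, reading the falling share as “relaxation towards an equilibrium share”.

The flask gives 89.7%, 86.2% and 59.7%, with target ahead at 48.5% against 32.8%. That is a ratio of 1.48 against the carried 1.54.

    starting material → intermediate (k = 0.0393 min⁻¹)
    intermediate ⇌ target (K = 2.52, k = 0.0267 min⁻¹)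
    intermediate ⇌ isomer of the product (K = 2.74, k = 0.00295 min⁻¹)
    starting material ⇌ dormant form (K = 0.287, k = 0.0227 min⁻¹)

At 12.0 h this flask also holds 18.7% as intermediate, outside the ratio, and the undoing of dormant form into starting material makes no difference to the share at that time.

For a neighbour charged at 0.036 M, the end ratio 1.54 again gives 60.6% with target ahead. The neighbour gives 59.7% at 12 h, with target at 48.5% and isomer of the product at 32.8%.

Readings and results were generated by integration for substances that don't exist; the scatter is artificial.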